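## Retrosynthetic overview

1. Glabrol ⇒ a 2'-hydroxychalcone carrying both prenyl groups, by disconnecting O1–C2 (oxa-Michael); this chalcone is never isolated.
2. Ring A of that chalcone ⇒ a [4+2] benzannulation (C4a–C8a and C5–C6, with loss of MeOSiMe3) between a 2-prenyl 1-methoxy-1,3-bis(silyloxy)diene and the terminal alkyne of an aryl enynone.
3. Diene ⇒ methyl acetoacetate + prenyl bromide (alkylation, one-pot double silylation).
4. Enynone ⇒ 4-hydroxybenzaldehyde (ortho C-prenylation, Wittig to a Weinreb amide, ethynyl Grignard).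
5. Ring order: ring B is bought; ring A and then ring C form one after the other in the final one-flask operation, with C2 set by a chiral bifunctional thiourea. No protecting-group steps.

Assumption: the quinidine-derived thiourea is taken to give the 2S product; if the sense of induction proves opposite, its quinine-derived pseudo-enantiomer is used in the same step.

## Route

Step 1
Reactants: 1 methyl acetoacetate
Product: 2 methyl 2-acetyl-5-methylhex-4-enoate (methyl 2-prenylacetoacetate, racemic)
Conditions: NaH (1.0 equiv), THF, 0 °C; prenyl bromide (0.9 equiv), 0 °C → rt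
Reagents that add atoms: prenyl bromide, CC(C)=CCBr
Why: The enolate of 1 generated with NaH is C-alkylated by the allylic bromide (SN2 acetoacetic ester alkylation); the new centre is enolisable and becomes sp2 in step 2.

Step 2
Reactants: 2 methyl 2-acetyl-5-methylhex-4-enoate
Product: 4 1-methoxy-2-(3-methylbut-2-enyl)-1,3-bis(trimethylsilyloxy)buta-1,3-diene, via silyl enol ether 3 (not isolated)
Conditions: TMSOTf (2.2 equiv), Et3N (2.5 equiv), Et2O, 0 °C → rt, 4 h; decant from the ammonium triflate layer under argon, concentrate, use crude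
Reagents that add atoms: trimethylsilyl trifluoromethanesulfonate, C[Si](C)(C)OS(=O)(=O)C(F)(F)F
Why: Soft enolisation first O-silylates the ketone enol, then O-silylates the ester carbonyl and removes a γ-proton from the methyl group, giving the Chan-type bis(silyloxy)diene in one pot (double silyl enol ether formation); no stereocentre is formed.

Step 3
Reactants: 5 4-hydroxybenzaldehyde
Product: 6 4-hydroxy-3-(3-methylbut-2-enyl)benzaldehyde
Conditions: prenyl bromide (1.1 equiv), KOH (10 % aq), rt, 24 h; acidify to pH 5, chromatography (recover 5)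
Reagents that add atoms: prenyl bromide, CC(C)=CCBr
Why: In water the hydrogen-bonded phenoxide reacts as an ambident nucleophile at the ortho carbon (para position blocked by CHO), a direct phenoxide ortho C-prenylation followed by rearomatisation.

Step 4
Reactants: 6 4-hydroxy-3-(3-methylbut-2-enyl)benzaldehyde
Product: 7 (E)-3-[4-hydroxy-3-(3-methylbut-2-enyl)phenyl]-N-methoxy-N-methylprop-2-enamide
Conditions: Ph3P=CHC(O)N(OMe)Me (1.2 equiv), toluene, 90 °C, 12 h
Reagents that add atoms: N-methoxy-N-methyl-2-(triphenylphosphoranylidene)acetamide, CON(C)C(=O)C=P(c1ccccc1)(c1ccccc1)c1ccccc1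
Why: Wittig olefination with a stabilised amide ylide tolerates the free phenol and gives the E-alkene selectively.

Step 5
Reactants: 7 (E)-3-[4-hydroxy-3-(3-methylbut-2-enyl)phenyl]-N-methoxy-N-methylprop-2-enamide
Product: 8 (E)-1-[4-hydroxy-3-(3-methylbut-2-enyl)phenyl]pent-1-en-4-yn-3-one
Conditions: HC≡CMgBr (0.5 M in THF, 4 equiv), THF, 0 °C → rt, 3 h; inverse quench into 1 M HCl at 0 °C; use promptly
Reagents that add atoms: ethynylmagnesium bromide, C#C[Mg]Br
Why: After deprotonation of the phenol the alkynyl Grignard adds once to the Weinreb amide because the MgBr-chelated tetrahedral adduct survives until the quench (Weinreb ketone synthesis), and the cold acidic inverse quench protonates the released amine before it can add to the ynone.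

Step 6
Reactants: 8 (E)-1-[4-hydroxy-3-(3-methylbut-2-enyl)phenyl]pent-1-en-4-yn-3-one; 4 1-methoxy-2-(3-methylbut-2-enyl)-1,3-bis(trimethylsilyloxy)buta-1,3-diene
Product: 13 (2S)-glabrol, via enynone TMS ether 9 (not isolated), via Diels–Alder cycloadduct 10 (not isolated), via chalcone bis-TMS ether 11 (not isolated), via flavanone bis-TMS ether 12 (not isolated)
Conditions: N,O-bis(trimethylsilyl)acetamide (0.55 equiv), toluene, rt, 1 h; then 4 (1.05 equiv), 0 → 40 °C, 12 h; then N-[3,5-bis(trifluoromethyl)phenyl]-N'-[(9R)-6'-methoxycinchonan-9-yl]thiourea (10 mol %), −20 → 0 °C, 48 h; then citric acid, MeOH/H2O, 0 °C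
Reagents that add atoms: none
Why: Proposed new method: the electron-rich diene 4 adds with its CH2 terminus to the alkyne β-carbon and its ketene-acetal carbon to the α-carbon of the ynone (Diels–Alder benzannulation, the aryl enone being a far poorer dienophile), the doubly allylic ketal carbon of 10 then loses MeOSiMe3 under amine base to aromatise ring A with the free OH ortho to the carbonyl, and the bifunctional catalyst (quinuclidine N deprotonating this chelated phenol, thiourea hydrogen-bonding the enone C=O) delivers the phenoxide 6-endo to one face of the β-carbon to close ring C and set C2 as S; the closest known reaction types are the [4+2] benzannulation of 1-alkoxy-1,3-bis(silyloxy)dienes with alkynones to give 2,4-dihydroxyaryl ketones and the cinchona-thiourea-catalysed enantioselective intramolecular oxa-Michael cyclisation of 2'-hydroxychalcones to flavanones.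

## Compound list

1 | methyl acetoacetate (methyl 3-oxobutanoate) | COC(=O)CC(C)=O | starting material
2 | methyl 2-acetyl-5-methylhex-4-enoate (racemic, enolisable centre) | COC(=O)C(CC=C(C)C)C(C)=O | intermediate
3 | methyl 2-(3-methylbut-2-enyl)-3-(trimethylsilyloxy)but-2-enoate (E/Z mixture) | COC(=O)C(CC=C(C)C)=C(C)O[Si](C)(C)C | intermediate
4 | 1-methoxy-2-(3-methylbut-2-enyl)-1,3-bis(trimethylsilyloxy)buta-1,3-diene (ketene-acetal geometry not defined; lost in step 6) | COC(O[Si](C)(C)C)=C(CC=C(C)C)C(=C)O[Si](C)(C)C | intermediate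
5 | 4-hydroxybenzaldehyde | O=Cc1ccc(O)cc1 | starting material
6 | 4-hydroxy-3-(3-methylbut-2-enyl)benzaldehyde | CC(C)=CCc1cc(C=O)ccc1O | intermediate
7 | (E)-3-[4-hydroxy-3-(3-methylbut-2-enyl)phenyl]-N-methoxy-N-methylprop-2-enamide | CON(C)C(=O)/C=C/c1ccc(O)c(CC=C(C)C)c1 | intermediate
8 | (E)-1-[4-hydroxy-3-(3-methylbut-2-enyl)phenyl]pent-1-en-4-yn-3-one | C#CC(=O)/C=C/c1ccc(O)c(CC=C(C)C)c1 | intermediate
9 | (E)-1-[3-(3-methylbut-2-enyl)-4-(trimethylsilyloxy)phenyl]pent-1-en-4-yn-3-one | C#CC(=O)/C=C/c1ccc(O[Si](C)(C)C)c(CC=C(C)C)c1 | intermediate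
10 | (E)-1-[6-methoxy-5-(3-methylbut-2-enyl)-4,6-bis(trimethylsilyloxy)cyclohexa-1,4-dien-1-yl]-3-[3-(3-methylbut-2-enyl)-4-(trimethylsilyloxy)phenyl]prop-2-en-1-one (racemic at the ketal carbon) | COC1(O[Si](C)(C)C)C(CC=C(C)C)=C(O[Si](C)(C)C)CC=C1C(=O)/C=C/c1ccc(O[Si](C)(C)C)c(CC=C(C)C)c1 | intermediate
11 | (E)-1-[2-hydroxy-3-(3-methylbut-2-enyl)-4-(trimethylsilyloxy)phenyl]-3-[3-(3-methylbut-2-enyl)-4-(trimethylsilyloxy)phenyl]prop-2-en-1-one | CC(C)=CCc1cc(/C=C/C(=O)c2ccc(O[Si](C)(C)C)c(CC=C(C)C)c2O)ccc1O[Si](C)(C)C | intermediate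
12 | (2S)-8-(3-methylbut-2-enyl)-2-[3-(3-methylbut-2-enyl)-4-(trimethylsilyloxy)phenyl]-7-(trimethylsilyloxy)chroman-4-one | CC(C)=CCc1cc([C@@H]2CC(=O)c3ccc(O[Si](C)(C)C)c(CC=C(C)C)c3O2)ccc1O[Si](C)(C)C | intermediate
13 | glabrol, (2S)-7-hydroxy-2-[4-hydroxy-3-(3-methylbut-2-enyl)phenyl]-8-(3-methylbut-2-enyl)chroman-4-one | CC(C)=CCc1cc([C@@H]2CC(=O)c3ccc(O)c(CC=C(C)C)c3O2)ccc1O | target

## Step count and risks

Total steps: 6 (steps 1–2 make the diene, steps 3–5 the enynone, step 6 joins them).
Longest linear sequence: 4 steps (5 → 6 → 7 → 8 → 13).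

**Risk 1, step 6.** The telescoped benzannulation and asymmetric ring closure is unprecedented as one operation. Enantioselectivity for a non-activated, electron-rich 2'-hydroxychalcone may be only moderate, the oxa-Michael equilibrium may leave chalcone, and silyl by-products may interfere with the catalyst. Recrystallisation is the first remedy for modest ee. The fallback sets out from 8 and 4 and comes back at 13. The same benzannulation is run with DBU (10 mol %) in place of the thiourea, giving the racemic flavanone bis-TMS ether F1. The citric acid work-up then gives racemic glabrol F2. TBSCl and imidazole in DMF give the racemic bis-TBS ether F3. Kinetic resolution by asymmetric transfer hydrogenation follows ([RhCl2(C5Me5)]2, (R,R)-TsDPEN, HCO2H/Et3N 5:2, EtOAc, rt, stopped near 52 % conversion). It reduces the 2R enantiomer to the cis-(2R,4R)-flavan-4-ol bis-TBS ether F4 and leaves the (2S)-flavanone bis-TBS ether F5. After chromatographic separation, KHF2 in MeOH at rt desilylates F5 to 13. Here the stereocentre comes from resolution of a ketone rather than from the cyclisation.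

**Risk 2, step 5.** The magnesium phenoxide deactivates the vinylogous amide, and the terminal ynone can be lost to conjugate addition of the liberated amine or to polymerisation. The fallback sets out from 6 and comes back at 8. Wittig reaction of 6 with Ph3P=CHCHO (toluene, 80 °C) gives (E)-3-[4-hydroxy-3-(3-methylbut-2-enyl)phenyl]prop-2-enal F6. HC≡CMgBr (3 equiv, THF, 0 °C) adds 1,2 to give racemic (E)-1-[4-hydroxy-3-(3-methylbut-2-enyl)phenyl]pent-1-en-4-yn-3-ol F7. MnO2 in CH2Cl2 at rt oxidises this allylic-propargylic alcohol to 8. No nucleophilic amine is ever present with the ynone.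

**Risk 3, step 3.** Direct C-prenylation is low-yielding, with O-prenyl and diprenyl by-products. The fallback sets out from 5 and comes back at 6. 3-Chloro-3-methylbut-1-yne with DBU and catalytic CuCl2 in MeCN at 0 °C gives 4-[(2-methylbut-3-yn-2-yl)oxy]benzaldehyde F8. Semi-hydrogenation (H2, Pd/CaCO3 poisoned with Pb(OAc)2, quinoline, EtOAc) gives 4-[(2-methylbut-3-en-2-yl)oxy]benzaldehyde F9. Heating in N,N-diethylaniline at 180 °C effects the aromatic Claisen rearrangement to 6, placing the prenyl group ortho to the OH.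

## Further compounds

F1 | step 6 | racemic 8-(3-methylbut-2-enyl)-2-[3-(3-methylbut-2-enyl)-4-(trimethylsilyloxy)phenyl]-7-(trimethylsilyloxy)chroman-4-one | CC(C)=CCc1cc(C2CC(=O)c3ccc(O[Si](C)(C)C)c(CC=C(C)C)c3O2)ccc1O[Si](C)(C)C
F2 | step 6 | racemic glabrol | CC(C)=CCc1cc(C2CC(=O)c3ccc(O)c(CC=C(C)C)c3O2)ccc1O
F3 | step 6 | racemic 7-(tert-butyldimethylsilyloxy)-2-[4-(tert-butyldimethylsilyloxy)-3-(3-methylbut-2-enyl)phenyl]-8-(3-methylbut-2-enyl)chroman-4-one | CC(C)=CCc1cc(C2CC(=O)c3ccc(O[Si](C)(C)C(C)(C)C)c(CC=C(C)C)c3O2)ccc1O[Si](C)(C)C(C)(C)C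
F4 | step 6 | (2R,4R)-7-(tert-butyldimethylsilyloxy)-2-[4-(tert-butyldimethylsilyloxy)-3-(3-methylbut-2-enyl)phenyl]-8-(3-methylbut-2-enyl)chroman-4-ol | CC(C)=CCc1cc([C@H]2C[C@@H](O)c3ccc(O[Si](C)(C)C(C)(C)C)c(CC=C(C)C)c3O2)ccc1O[Si](C)(C)C(C)(C)C
F5 | step 6 | (2S)-7-(tert-butyldimethylsilyloxy)-2-[4-(tert-butyldimethylsilyloxy)-3-(3-methylbut-2-enyl)phenyl]-8-(3-methylbut-2-enyl)chroman-4-one | CC(C)=CCc1cc([C@@H]2CC(=O)c3ccc(O[Si](C)(C)C(C)(C)C)c(CC=C(C)C)c3O2)ccc1O[Si](C)(C)C(C)(C)C
F6 | step 5 | (E)-3-[4-hydroxy-3-(3-methylbut-2-enyl)phenyl]prop-2-enal | O=C/C=C/c1ccc(O)c(CC=C(C)C)c1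
F7 | step 5 | racemic (E)-1-[4-hydroxy-3-(3-methylbut-2-enyl)phenyl]pent-1-en-4-yn-3-ol | C#CC(O)/C=C/c1ccc(O)c(CC=C(C)C)c1
F8 | step 3 | 4-[(2-methylbut-3-yn-2-yl)oxy]benzaldehyde | C#CC(C)(C)Oc1ccc(C=O)cc1
F9 | step 3 | 4-[(2-methylbut-3-en-2-yl)oxy]benzaldehyde | C=CC(C)(C)Oc1ccc(C=O)cc1
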